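Every part of a charge has to stand somewhere, so in the summer and dusk runs I counted what the readings did not show.

| flask | starting material | gas phase | remark | time |
|---|---|---|---|---|
| summer | 0.40 M (in portions, 4) | 200 mM (held) | the very flask that is asked about, followed so far; portions every 8.0 min |  |
| dusk | 0.60 M (in portions, 4) | 200 mM (held) | run made earlier; portions every 8.0 min |  |
| flask | 0.40 M (in portions, 4) | 200 mM (held) | the portions of starting material follow each other after 8.0 min, the first at the start | 10 h |

| run | time / h | starting material / % | product / % |
|---|---|---|---|
| summer | 0.200 | 46 | 0 |
| summer | 0.667 | 70 | 2 |
| summer | 1.00 | 57 | 6 |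
| summer | 1.50 | 40 | 8 |
| summer | 2.50 | 28 | 13 |
| summer | 3.00 | 27 | 15 |
| dusk | 1.50 | 40 | 12 |
| dusk | 3.00 | 25 | 14 |
| dusk | 5.00 | 22 | 23 |
| dusk | 6.00 | 20 | 21 |
| dusk | 8.00 | 16 | 29 |
| dusk | 10.0 | 18 | 31 |

(each reading ± 2 percentage points)

- the analysis behind the earlier runs scatters by 2 percentage points, standard deviation
- at the start none of the gas phase is in solution
- what has gone from starting material into another species counts as reacted, even if it can come back

- share of the starting material used up at 10 h
- product at 10 h, in percent of the starting material charged
- amount of product if the flask were left three thousand times as long, in percent of the starting material charged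

At 3.00 h in summer, starting material and product left 58.0% of the charge unaccounted for, which I took to be held in a hidden form. I folded the readings into one number, the free share: starting material divided by everything not yet product. An even split would give 0.5. Pooling dusk from 5.00 h onward gave 0.257, which is lower. At 3.00 h, summer read 0.318 and dusk 0.291, despite charges of 0.40 M and 0.60 M.

One number was not enough: it divides what remains, but does not say how much remains. For that I borrowed dusk's product at 10 h, 31%, since the two runs had read 15% and 14% at 3.00 h. The share then left 17.7% as starting material, so I committed to 82.3% used up. Dusk's share read 0.286 at 5.00 h and 0.261 at 10.0 h while its product read 23% and then 31%, so I expected the hidden form to feed product, and product to end near the whole charge.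

The forecast gave 82% used up, 31% product at 10 h and 97% product after the long wait, holding that “the reservoir drains through starting material into product”. The simulated summer flask gave 82.9%, 31.0% and 100%, in the same order.

    gas phase ⇌ dissolved gas, rate k1*(csat - [dissolved gas]) (kL = 8.51 h⁻¹)
    starting material ⇌ dormant form (K = 2.70, k = 0.740 h⁻¹)
    starting material + dissolved gas → product (k = 0.598 L mol⁻¹ h⁻¹)

At 0.193 h in the summer flask, starting material had a half-life of 0.94 h by the forward step into the dormant form alone, against 7.2 h by the step into product, so it entered the dormant form faster. My share gives 17.7% starting material at 10.0 h against 17.1% in the flask, and for the same flask left until 25 h, with product at 55.7%, it gives 11.4% against 11.0%.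

The runs were generated by integration with constants of no real substance; scatter was added.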